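## Structural features

The target is a germacranolide: a ten-membered carbocycle (C1–C10) with an α-methylene-γ-butyrolactone trans-fused across C6–C7 (oxygen on C6, carbonyl C12, exocyclic C11=C13). The ring holds two Z trisubstituted alkenes, C4=C5 (methyl C15) and C9=C10 (methyl C14), separated on each side by three atoms (C1–C2–C3 and C6–C7–C8). It is therefore a (Z,Z)-cyclodeca-1,6-diene in which every sp3 ring carbon except C2 is an allylic stereocentre. C6, C7 and C8 form a contiguous all-syn triad (6S,7R,8R), whereas the C1 and C3 carbinols (1S,3S) are 1,3-anti, trans on the ring, and are separated from the triad by the two alkenes. Fragile elements are the methylene lactone (Michael acceptor), the angelate (easy Z to E isomerisation to the tiglate), three allylic C–O bonds, and any β-hydroxy ketone or Z-enal met on the way. The real difficulty is to close the ten-membered ring and to set the remote C1/C3 pair correctly relative to C6–C8 with no stereocentre in between. The C1(OH)–C2H2–C3(OH) unit is an aldol at the alcohol level and maps onto a 4,5-dihydroisoxazole (C3=N–O–C1 over C2). The key step adds a C3 nitrile oxide to the C1=C2 end of a C9=C10–C1=C2 diene, which forms C2–C3 and O–C1, closes the carbocycle, and stores both diol oxygens in a ring that tolerates base, fluoride and acylation.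

## Logic of the disconnections

39 ⇒ 37 (through 38). The C11=C13 π bond is traced back to a C13–N single bond. The methylene lactone is the most reactive group of 39, so it is unmasked last. The gain is that no intermediate carries a Michael acceptor. The demand is that quaternisation and β-elimination run under conditions mild enough for the angelate and the two allylic alcohols.

37 ⇒ 36 ⇒ 34 (through 35). The C3–H bond is cut (carbinol to ketone), then the C3 carbonyl and O1 are reconnected through nitrogen (N–O bond). C3 can be derived from C1 by internal hydride delivery, and the heterocycle is a robust mask for the aldol. The gain is that C1 and C3 need no protecting group at any stage. The demands are a chemoselective N–O cleavage and a directed reduction that is anti.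

34 ⇒ 31 + 32, 31 ⇒ 30, 30 ⇒ 28 (through 33 and 29). The cuts are the O8–acyl bond, the O8–Si bond and the C11–C13 bond. All three operations are done while C1/C3 are locked in the heterocycle, so only one hydroxyl is ever free. The demands are enolisation of the lactone in preference to the C2–H of the heterocycle, and acylation without Z to E isomerisation.

28 ⇒ 25 (through 27 and 26). The cuts are C2–C3 and O–C1. This opens both the carbocycle and the heterocycle and removes C1 as a stereocentre. The demands on the forward step are set into the design of 25: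
- O8 carries a bulky silyl group on purpose, because with the 9Z geometry it decides which diene face the dipole can reach.
- The dipole is generated slowly at high dilution.
- Every other dipolarophile (methylene lactone, angelate) is absent.

25 ⇒ 24 ⇒ 23 ⇒ 22. These are functional-group changes at C3 only (oxime, aldehyde, alcohol, silyl ether). The demand is that the Z geometry at C4=C5 survives the enal stage.

22 ⇒ 19 + 15 (through 21 and 20). The cuts are C5–C6 and O6–C12. This gives two fragments of similar size, with the 4Z alkene preformed in 19 and the C7/C8 pair preformed in 15. The demands are Felkin–Anh addition at C6 (6S) and lactonisation through O6 only, which is why O8 is silylated and C12 is a tert-butyl ester until then.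

15 ⇒ 14 ⇒ 13 ⇒ 11 + 12. The cuts are C10–C1 (sp2–sp2) and the acyl–auxiliary bond at C6. The diene is made from a vinyl iodide after the aldol, because a Z-dienal would not keep its geometry. The demands are coupling with retention and temperatures low enough to avoid a 1,5-hydrogen shift in the Z-diene.

11 ⇒ 10 ⇒ 8 + 4 (through 9). The cut is C7–C8, a syn-aldol retron. One auxiliary-controlled step sets both centres. The demand is enolisation at the imide α-carbon and not next to the ester.

8 ⇒ 5 + 6 (through 7); 4 ⇒ 3 ⇒ 2 ⇒ 1; 19 ⇒ 18 ⇒ 16 (through 17). These are N-acylation, a hydroiodination/redox sequence and a carbometalation/iodination. They lead to commercial materials and fix both Z geometries by anti addition across alkynes.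

## Other disconnections considered

Alternative 1: The cut is at C5–C6 and C4–C15, with no ring closure. In the forward step MeMgBr with catalytic CuI adds anti across the alkyne of alkynol A1. The resulting five-membered chelated (Z)-vinylmagnesium alkoxide adds to aldehyde A2 to give seco chain A3.
- In favour: three components are joined in one flask, the 4Z geometry and C15 come from one carbometalation, the C3 hydroxyl needs no protection, and C3 is set beforehand by reagent control. On the last point it is the better plan, because the chosen route relays C3 from C1.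
- Against: the chelated magnesium reagent is basic and Lewis acidic, so α-epimerisation of A2 and chelate-controlled (anti-Felkin) addition are real risks. The vinyl iodide of A2 is exposed to Grignard and copper species. The ten-membered ring is still open, and a later closure at C10–C1 would create C1 without a controlling element.
- Comparison: on structure it delivers C3 and C6 but neither the ring nor C1, whereas the chosen step delivers ring and C1 together. On mechanism a polar addition is more predictable than a medium-ring cycloaddition, so here the alternative is the better. On step economy it is equal up to the seco stage (the chosen route uses the same carbometalation on 16, trapped with iodine) but longer afterwards, because three hydroxyls must be differentiated.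

Alternative 2: The cut is C1–C2. In the forward step nBuLi deprotonates the allylic dithiane of seco iodide A4, and the anion displaces the primary iodide to give the spiro-dithiane ring A5.
- In favour: C3 is preset and ring closure is separated from stereogenesis. No dipole is involved, so other alkenes cannot compete; on chemoselectivity toward alkenes it is the better. The methylene lactone can later come from an allylic alcohol without enolate chemistry, which is also a point in its favour.
- Against: the 2-alkenyl dithiane anion is ambident, and γ-attack would give an eight-membered ring. An SN2 closure to a ten-membered ring is entropically poor. The electrophile is a β-silyloxy iodide prone to elimination. Dithiane removal next to two allylic ethers and a diene is harsh.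
- Comparison: on structure it gives the ring but leaves C1 as a masked ketone, to be reduced under direction from O3. That is the same relay logic as the chosen plan in the opposite direction, and equal in merit. On step economy four protecting groups of three kinds and the late oxidation of C12 make it longer.

Alternative 3: The cut is C12–O and C11–C12, with the lactone carbonyl coming from CO. In the forward step PdCl2 with thiourea under CO converts the C6 hydroxyl of ethynyl carbinol A6 into an alkoxycarbonyl-palladium species, which adds syn across the alkyne. Protonolysis gives the methylene lactone A7.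
- In favour: lactone ring and exocyclic methylene arise in one neutral step with the angelate already in place. For that unit it is the equal or the better of the chosen three-operation sequence (aminomethylation, quaternisation, elimination).
- Against: it does not close the carbocycle. A6 needs an ethynyl-bearing C7 stereocentre inside a preformed ten-membered ring, which is harder to make than the succinate-derived C7. Divalent palladium next to an allylic alcohol and an allylic ester invites ionisation. A terminal alkyne is itself a dipolarophile, so it could not be carried through the chosen ring closure.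
- Comparison: on mechanism the carbonylation is well behaved on simple homopropargylic alcohols. On structure and overall step economy it moves the difficulty into A6 and leaves C1/C3 unsolved, so it is not better as a whole.

Key step: step 16

Assumption: atoms are numbered as in germacrane (ring C1–C10, C14 on C10, C15 on C4, lactone carbons C11–C13), "3,1-(nitrilooxy)" means the C3=N–O–C1 dihydroisoxazole bridge, TBS is tert-butyl(dimethyl)silyl, and 6 and 32 are taken as commercial.

Step 1
Reactants: 1 ethyl but-2-ynoate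
Product: 2 ethyl (2Z)-3-iodobut-2-enoate
Conditions: NaI, AcOH, 115 °C
Reagents that add atoms: sodium iodide, [Na+].[I-]
Why: Conjugate hydroiodination of an ynoate; iodide adds at C3 and protonation is anti, which puts iodine cis to the ester (Z), the geometry later needed at C9=C10.

Step 2
Reactants: 2 ethyl (2Z)-3-iodobut-2-enoate
Product: 3 (2Z)-3-iodobut-2-en-1-ol
Conditions: iBu2AlH (2.2 equiv), CH2Cl2, −78 → 0 °C; aq. potassium sodium tartrate
Reagents that add atoms: none
Why: Standard 1,2-reduction of a conjugated ester to the allylic alcohol; the vinyl iodide and the alkene geometry are not touched.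

Step 3
Reactants: 3 (2Z)-3-iodobut-2-en-1-ol
Product: 4 (2Z)-3-iodobut-2-enal
Conditions: MnO2, CH2Cl2, 20 °C, dark
Reagents that add atoms: none
Why: Allylic oxidation on MnO2 under neutral conditions should keep the Z geometry; the aldehyde is used at once in step 5.

Step 4
Reactants: 5 4-tert-butoxy-4-oxobutanoic acid (mono-tert-butyl succinate); 6 (4S)-4-benzyl-1,3-oxazolidin-2-one
Product: 8 tert-butyl 4-[(4S)-4-benzyl-2-oxo-1,3-oxazolidin-3-yl]-4-oxobutanoate, via mixed pivalic anhydride 7 (not isolated)
Conditions: PivCl, Et3N, THF, −20 °C; then 6, LiCl, −20 → 20 °C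
Reagents that add atoms: none
Why: N-acylation of the oxazolidinone by a mixed anhydride in the presence of LiCl; the tert-butyl ester is inert and the free acid end is the only one activated.

Step 5
Reactants: 8 tert-butyl 4-[(4S)-4-benzyl-2-oxo-1,3-oxazolidin-3-yl]-4-oxobutanoate; 4 (2Z)-3-iodobut-2-enal
Product: 10 tert-butyl (3S,4S,5Z)-3-[(4S)-4-benzyl-2-oxo-1,3-oxazolidine-3-carbonyl]-4-hydroxy-6-iodohept-5-enoate, via boron enolate 9 (not isolated)
Conditions: Bu2BOTf, iPr2NEt, CH2Cl2, −78 → 0 °C; then 4, −78 → 0 °C; H2O2, pH 7 buffer, MeOH, 0 °C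
Reagents that add atoms: none
Why: Evans syn aldol: the Z(O)-boron enolate forms only at the imide α-carbon and reacts through a chair (Zimmerman–Traxler) transition state on the face away from the benzyl group, which sets C7 and C8 together (3S,4S in 10).

Step 6
Reactants: 10 tert-butyl (3S,4S,5Z)-3-[(4S)-4-benzyl-2-oxo-1,3-oxazolidine-3-carbonyl]-4-hydroxy-6-iodohept-5-enoate
Product: 11 tert-butyl (3S,4S,5Z)-3-[(4S)-4-benzyl-2-oxo-1,3-oxazolidine-3-carbonyl]-4-TBSO-6-iodohept-5-enoate
Conditions: TBSOTf, 2,6-lutidine, CH2Cl2, −78 °C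
Reagents that add atoms: tert-butyldimethylsilyl triflate, CC(C)(C)[Si](C)(C)OS(=O)(=O)C(F)(F)F
Why: Silylation of the hindered aldol hydroxyl with a silyl triflate; it blocks retro-aldol and lactonisation of O8 onto the γ-ester and installs the bulky group used for face control in step 16.

Step 7
Reactants: 11 tert-butyl (3S,4S,5Z)-3-[(4S)-4-benzyl-2-oxo-1,3-oxazolidine-3-carbonyl]-4-TBSO-6-iodohept-5-enoate; 12 tributyl(ethenyl)stannane
Product: 13 tert-butyl (3S,4R,5Z)-3-[(4S)-4-benzyl-2-oxo-1,3-oxazolidine-3-carbonyl]-4-TBSO-6-methylocta-5,7-dienoate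
Conditions: Pd2(dba)3, AsPh3, CuI, NMP, 20 °C
Reagents that add atoms: none
Why: Stille coupling: oxidative addition of zerovalent palladium to the vinyl iodide and vinyl transfer from tin both go with retention, giving the 9Z diene; room temperature avoids a 1,5-hydrogen shift in the Z-diene (the C8 descriptor changes only because iodine is replaced by carbon).

Step 8
Reactants: 13 tert-butyl (3S,4R,5Z)-3-[(4S)-4-benzyl-2-oxo-1,3-oxazolidine-3-carbonyl]-4-TBSO-6-methylocta-5,7-dienoate
Product: 14 tert-butyl (3R,4R,5Z)-4-TBSO-3-(hydroxymethyl)-6-methylocta-5,7-dienoate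
Conditions: LiBH4, MeOH (1 equiv), Et2O, 0 °C
Reagents that add atoms: none
Why: Reductive removal of the oxazolidinone from a silyl-protected aldol adduct; the exocyclic imide carbonyl is reduced much faster than a tert-butyl ester, and the γ-hydroxy tert-butyl ester does not lactonise without acid.

Step 9
Reactants: 14 tert-butyl (3R,4R,5Z)-4-TBSO-3-(hydroxymethyl)-6-methylocta-5,7-dienoate
Product: 15 tert-butyl (3S,4R,5Z)-4-TBSO-3-formyl-6-methylocta-5,7-dienoate
Conditions: Dess–Martin periodinane, NaHCO3, CH2Cl2, 0 → 20 °C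
Reagents that add atoms: none
Why: Buffered periodinane oxidation of a primary alcohol to the aldehyde without epimerising the α-centre C7; the aldehyde is used crude.

Step 10
Reactants: 16 prop-2-yn-1-ol
Product: 18 (2Z)-3-iodo-2-methylprop-2-en-1-ol, via vinylmagnesium alkoxide 17 (not isolated)
Conditions: MeMgBr (2.5 equiv), CuI (10 mol%), THF, −10 → 20 °C; then I2, −78 → 0 °C
Reagents that add atoms: methylmagnesium bromide, C[Mg]Br; iodine, II
Why: Copper-catalysed anti carbomagnesiation of the propargylic alkoxide puts the methyl on the inner carbon and gives the five-membered chelate 17; iodinolysis with retention gives the Z-iodide, the future 4Z alkene with C15.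

Step 11
Reactants: 18 (2Z)-3-iodo-2-methylprop-2-en-1-ol
Product: 19 tert-butyl{[(2Z)-3-iodo-2-methylprop-2-en-1-yl]oxy}dimethylsilane
Conditions: TBSCl, imidazole, CH2Cl2, 0 → 20 °C
Reagents that add atoms: tert-butyldimethylsilyl chloride, CC(C)(C)[Si](C)(C)Cl
Why: Routine silylation of a primary alcohol; a primary TBS ether survives iodine–lithium exchange at −78 °C and can later be removed in the presence of the secondary one.

Step 12
Reactants: 19 tert-butyl{[(2Z)-3-iodo-2-methylprop-2-en-1-yl]oxy}dimethylsilane; 15 tert-butyl (3S,4R,5Z)-4-TBSO-3-formyl-6-methylocta-5,7-dienoate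
Product: 22 (4R,5S)-4-[(1R,2Z)-1-TBSO-3-methylpenta-2,4-dien-1-yl]-5-[(1Z)-3-TBSO-2-methylprop-1-en-1-yl]oxolan-2-one, via vinyllithium 20 (not isolated), via lithium alkoxide 21 (not isolated)
Conditions: 19, tBuLi (2.0 equiv), Et2O, −78 °C; then 15, −78 °C; then THF, −78 → 20 °C
Reagents that add atoms: none
Why: Iodine–lithium exchange with retention gives 20, which adds to the aldehyde in the Felkin–Anh sense (anti to the larger C8 branch, past H7), setting 6S syn to the C11 branch; on warming the C6 alkoxide closes onto the tert-butyl ester (5-exo acyl substitution) to the trans-lactone, while O8 stays silylated and cannot compete.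

Step 13
Reactants: 22 (4R,5S)-4-[(1R,2Z)-1-TBSO-3-methylpenta-2,4-dien-1-yl]-5-[(1Z)-3-TBSO-2-methylprop-1-en-1-yl]oxolan-2-one
Product: 23 (4R,5S)-4-[(1R,2Z)-1-TBSO-3-methylpenta-2,4-dien-1-yl]-5-[(1Z)-3-hydroxy-2-methylprop-1-en-1-yl]oxolan-2-one
Conditions: HF·pyridine, pyridine, THF, 0 °C
Reagents that add atoms: none
Why: Buffered fluoride cleaves the unhindered primary allylic silyl ether much faster than the secondary one flanked by C7 and the diene; the buffer prevents ionisation at the dienylic C8–O bond.

Step 14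
Reactants: 23 (4R,5S)-4-[(1R,2Z)-1-TBSO-3-methylpenta-2,4-dien-1-yl]-5-[(1Z)-3-hydroxy-2-methylprop-1-en-1-yl]oxolan-2-one
Product: 24 (2Z)-3-{(2S,3R)-3-[(1R,2Z)-1-TBSO-3-methylpenta-2,4-dien-1-yl]-5-oxooxolan-2-yl}-2-methylprop-2-enal
Conditions: MnO2, CH2Cl2, 0 → 20 °C, dark; filter, use at once
Reagents that add atoms: none
Why: Neutral allylic oxidation, the usual way to reach a Z-2-methyl-2-enal without isomerisation; the enal is not stored, because acid, base or nucleophiles would turn it into the E isomer.

Step 15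
Reactants: 24 (2Z)-3-{(2S,3R)-3-[(1R,2Z)-1-TBSO-3-methylpenta-2,4-dien-1-yl]-5-oxooxolan-2-yl}-2-methylprop-2-enal
Product: 25 (1E,2Z)-3-{(2S,3R)-3-[(1R,2Z)-1-TBSO-3-methylpenta-2,4-dien-1-yl]-5-oxooxolan-2-yl}-2-methylprop-2-enal oxime
Conditions: NH2OH·HCl, NaOAc, MeOH/H2O, 0 °C
Reagents that add atoms: hydroxylamine hydrochloride, NO.Cl
Why: Oxime formation at an aldehyde is fast at 0 °C under acetate buffer and faster than conjugate addition or lactone aminolysis; the oxime is far less prone to Z/E scrambling than the enal.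

Step 16
Reactants: 25 (1E,2Z)-3-{(2S,3R)-3-[(1R,2Z)-1-TBSO-3-methylpenta-2,4-dien-1-yl]-5-oxooxolan-2-yl}-2-methylprop-2-enal oxime
Product: 28 (1S,6S,7R,8R,4Z,9Z)-8-TBSO-3,1-(nitrilooxy)germacra-4,9-dien-12,6-olide, via hydroximoyl chloride 26 (not isolated), via nitrile oxide 27 (not isolated)
Conditions: aq. NaOCl (1.5 equiv), Et3N (0.1 equiv), CH2Cl2, 0 → 20 °C; 25 added over 12 h, ≤ 0.002 M
Reagents that add atoms: none
Why: Hypochlorite converts the aldoxime into hydroximoyl chloride 26, which loses HCl to the conjugated nitrile oxide 27; this adds in a concerted but asynchronous [3+2] (Huisgen) cycloaddition across C1=C2, carbon to the unsubstituted terminus C2 and oxygen to C1. The closest known reaction type is the intramolecular nitrile oxide–alkene cycloaddition that closes medium and large carbocycles as bridged 5-substituted dihydroisoxazoles. The ten-membered carbocycle closes in the bridged mode through the C2–C3 bond (C1 and C3 then spanned by O–N) and the dihydroisoxazole closes in the same event; the fused mode at C1 would give a nine-membered ring against the normal regiochemistry of a monosubstituted alkene. The ring being formed is a (Z,Z)-cyclodeca-1,6-diene, a ten-membered pattern with little transannular strain, and the two Z-alkenes and the trans-lactone already fold C3 toward C2. C1 is controlled by C8: allylic 1,3-strain across the Z C9=C10 bond holds H8 in the diene plane, so C7 (the tether) lies on one diene face and the silyloxy group on the other; the vinyl terminus can then only turn toward the tether face, and that trajectory gives 1S. Three selectivities are needed: C1=C2 over the trisubstituted C9=C10 (intrinsic order monosubstituted far above trisubstituted, and no fully substituted C–O centre is formed), ring closure over dimerisation to the furoxan (slow generation at high dilution), and no competing dipolarophile (methylene lactone and angelate are absent).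

Step 17
Reactants: 28 (1S,6S,7R,8R,4Z,9Z)-8-TBSO-3,1-(nitrilooxy)germacra-4,9-dien-12,6-olide
Product: 30 (1S,6S,7R,8R,11S,4Z,9Z)-13-(dimethylamino)-8-TBSO-3,1-(nitrilooxy)germacra-4,9-dien-12,6-olide, via lithium enolate 29 (not isolated)
Conditions: LiN(SiMe3)2 (1.15 equiv), THF, −78 °C; then Me2N=CH2 I, −78 → 0 °C
Reagents that add atoms: dimethylmethyleneammonium iodide, C[N+](C)=C.[I-]
Why: The silylamide enolises the lactone, the most acidic C–H (the C2–H of the dihydroisoxazole needs a stronger base), and the enolate is aminomethylated by the preformed iminium salt (Mannich reaction) anti to the C7–C8 bond; the new C11 centre is lost in step 22, and the amine serves as a masked methylene.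

Step 18
Reactants: 30 (1S,6S,7R,8R,11S,4Z,9Z)-13-(dimethylamino)-8-TBSO-3,1-(nitrilooxy)germacra-4,9-dien-12,6-olide
Product: 31 (1S,6S,7S,8R,11S,4Z,9Z)-13-(dimethylamino)-8-hydroxy-3,1-(nitrilooxy)germacra-4,9-dien-12,6-olide
Conditions: HF·pyridine, THF, 0 → 20 °C; aq. NaHCO3
Reagents that add atoms: none
Why: Fluoride-mediated cleavage of the secondary silyl ether; the dihydroisoxazole, the lactone and the amine are stable to HF·pyridine, and no Michael acceptor is present (the C7 descriptor changes by priority only).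

Step 19
Reactants: 31 (1S,6S,7S,8R,11S,4Z,9Z)-13-(dimethylamino)-8-hydroxy-3,1-(nitrilooxy)germacra-4,9-dien-12,6-olide; 32 (2Z)-2-methylbut-2-enoic acid (angelic acid)
Product: 34 (1S,6S,7R,8R,11S,4Z,9Z)-8-[(2Z)-2-methylbut-2-enoyloxy]-13-(dimethylamino)-3,1-(nitrilooxy)germacra-4,9-dien-12,6-olide, via mixed anhydride 33 (not isolated)
Conditions: 32, 2,4,6-trichlorobenzoyl chloride, Et3N, toluene, 20 °C; then 31, 60–80 °C
Reagents that add atoms: none
Why: Yamaguchi-type mixed-anhydride acylation without a nucleophilic catalyst is the known way to make angelates without isomerisation to tiglates; O8 is the only free hydroxyl because C1 and C3 are still inside the heterocycle.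

Step 20
Reactants: 34 (1S,6S,7R,8R,11S,4Z,9Z)-8-[(2Z)-2-methylbut-2-enoyloxy]-13-(dimethylamino)-3,1-(nitrilooxy)germacra-4,9-dien-12,6-olide
Product: 36 (1S,6S,7R,8R,11S,4Z,9Z)-8-[(2Z)-2-methylbut-2-enoyloxy]-13-(dimethylamino)-1-hydroxy-3-oxogermacra-4,9-dien-12,6-olide, via hydroxy imine 35 (not isolated)
Conditions: Mo(CO)6 (1.2 equiv), MeCN/H2O (10:1), 75 °C
Reagents that add atoms: water, O
Why: Zerovalent molybdenum cleaves the weak N–O bond reductively and the β-hydroxy imine 35 is hydrolysed to the β-hydroxy ketone; alkenes and esters are not reduced, and with the methylene masked as the amine there is no acceptor for the ammonia released.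

Step 21
Reactants: 36 (1S,6S,7R,8R,11S,4Z,9Z)-8-[(2Z)-2-methylbut-2-enoyloxy]-13-(dimethylamino)-1-hydroxy-3-oxogermacra-4,9-dien-12,6-olide
Product: 37 (1S,3S,6S,7R,8R,11S,4Z,9Z)-8-[(2Z)-2-methylbut-2-enoyloxy]-13-(dimethylamino)-1,3-dihydroxygermacra-4,9-dien-12,6-olide
Conditions: Me4NBH(OAc)3 (5 equiv), MeCN/AcOH (1:1), −30 °C
Reagents that add atoms: none
Why: Evans–Saksena reduction: ligand exchange binds the borohydride to O1 and hydride is delivered intramolecularly to C3 from the ring face of O1, so the new hydroxyl is trans (1,3-anti) to it, which gives 3S; the reagent leaves esters, the lactone and isolated alkenes alone.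

Step 22
Reactants: 37 (1S,3S,6S,7R,8R,11S,4Z,9Z)-8-[(2Z)-2-methylbut-2-enoyloxy]-13-(dimethylamino)-1,3-dihydroxygermacra-4,9-dien-12,6-olide
Product: 39 (1S,3S,6S,7R,8R,4Z,9Z)-8-[(2Z)-2-methylbut-2-enoyloxy]-1,3-dihydroxygermacra-4,9,11(13)-trien-12,6-olide (CNP0152559.1), via ammonium iodide 38 (not isolated)
Conditions: MeI, THF, 20 °C; then NaHCO3, CH2Cl2/H2O, 20 °C
Reagents that add atoms: none
Why: Methylation of the amine makes trimethylamine a leaving group and bicarbonate triggers β-elimination, the second stage of an Eschenmoser-type α-methylenation; no stereocentre is touched and the Michael acceptor appears only in the last step.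

## Compound list

1 | ethyl but-2-ynoate | CC#CC(=O)OCC | starting material
2 | ethyl (2Z)-3-iodobut-2-enoate | CCOC(=O)/C=C(/C)I | intermediate
3 | (2Z)-3-iodobut-2-en-1-ol | OC/C=C(/C)I | intermediate
4 | (2Z)-3-iodobut-2-enal | O=C/C=C(/C)I | intermediate
5 | 4-tert-butoxy-4-oxobutanoic acid | OC(=O)CCC(=O)OC(C)(C)C | starting material
6 | (4S)-4-benzyl-1,3-oxazolidin-2-one | O=C1OC[C@H](Cc2ccccc2)N1 | starting material
7 | 4-tert-butoxy-4-oxobutanoic pivalic anhydride (not isolated) | CC(C)(C)C(=O)OC(=O)CCC(=O)OC(C)(C)C | intermediate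
8 | tert-butyl 4-[(4S)-4-benzyl-2-oxo-1,3-oxazolidin-3-yl]-4-oxobutanoate | O=C(CCC(=O)OC(C)(C)C)N1C(=O)OC[C@@H]1Cc1ccccc1 | intermediate
9 | (Z)-dibutylboron enolate of 8 (not isolated) | CCCCB(CCCC)O/C(=C\CC(=O)OC(C)(C)C)N1C(=O)OC[C@@H]1Cc1ccccc1 | intermediate
10 | tert-butyl (3S,4S,5Z)-3-[(4S)-4-benzyl-2-oxo-1,3-oxazolidine-3-carbonyl]-4-hydroxy-6-iodohept-5-enoate | O=C(N1C(=O)OC[C@@H]1Cc1ccccc1)[C@@H](CC(=O)OC(C)(C)C)[C@H](O)/C=C(/C)I | intermediate
11 | tert-butyl (3S,4S,5Z)-3-[(4S)-4-benzyl-2-oxo-1,3-oxazolidine-3-carbonyl]-4-TBSO-6-iodohept-5-enoate | O=C(N1C(=O)OC[C@@H]1Cc1ccccc1)[C@@H](CC(=O)OC(C)(C)C)[C@H](O[Si](C)(C)C(C)(C)C)/C=C(/C)I | intermediate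
12 | tributyl(ethenyl)stannane | C=C[Sn](CCCC)(CCCC)CCCC | starting material
13 | tert-butyl (3S,4R,5Z)-3-[(4S)-4-benzyl-2-oxo-1,3-oxazolidine-3-carbonyl]-4-TBSO-6-methylocta-5,7-dienoate | O=C(N1C(=O)OC[C@@H]1Cc1ccccc1)[C@@H](CC(=O)OC(C)(C)C)[C@H](O[Si](C)(C)C(C)(C)C)/C=C(/C)C=C | intermediate
14 | tert-butyl (3R,4R,5Z)-4-TBSO-3-(hydroxymethyl)-6-methylocta-5,7-dienoate | OC[C@@H](CC(=O)OC(C)(C)C)[C@H](O[Si](C)(C)C(C)(C)C)/C=C(/C)C=C | intermediate
15 | tert-butyl (3S,4R,5Z)-4-TBSO-3-formyl-6-methylocta-5,7-dienoate | O=C[C@@H](CC(=O)OC(C)(C)C)[C@H](O[Si](C)(C)C(C)(C)C)/C=C(/C)C=C | intermediate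
16 | prop-2-yn-1-ol | C#CCO | starting material
17 | chelated (Z)-vinylmagnesium alkoxide, 4-methyl-2,5-dihydro-1,2-oxamagnesole (not isolated) | CC1=C[Mg]OC1 | intermediate
18 | (2Z)-3-iodo-2-methylprop-2-en-1-ol | OC/C(C)=C\I | intermediate
19 | tert-butyl{[(2Z)-3-iodo-2-methylprop-2-en-1-yl]oxy}dimethylsilane | CC(C)(C)[Si](C)(C)OC/C(C)=C\I | intermediate
20 | [(1Z)-3-TBSO-2-methylprop-1-en-1-yl]lithium (not isolated) | CC(C)(C)[Si](C)(C)OC/C(C)=C\[Li] | intermediate
21 | lithium alkoxide of tert-butyl (3R,4R,5Z)-4-TBSO-3-[(1S,2Z)-4-TBSO-1-hydroxy-3-methylbut-2-en-1-yl]-6-methylocta-5,7-dienoate (not isolated) | CC(C)(C)[Si](C)(C)OC/C(C)=C\[C@H](O[Li])[C@@H](CC(=O)OC(C)(C)C)[C@H](O[Si](C)(C)C(C)(C)C)/C=C(/C)C=C | intermediate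
22 | (4R,5S)-4-[(1R,2Z)-1-TBSO-3-methylpenta-2,4-dien-1-yl]-5-[(1Z)-3-TBSO-2-methylprop-1-en-1-yl]oxolan-2-one | CC(C)(C)[Si](C)(C)OC/C(C)=C\[C@@H]1OC(=O)C[C@H]1[C@H](O[Si](C)(C)C(C)(C)C)/C=C(/C)C=C | intermediate
23 | (4R,5S)-4-[(1R,2Z)-1-TBSO-3-methylpenta-2,4-dien-1-yl]-5-[(1Z)-3-hydroxy-2-methylprop-1-en-1-yl]oxolan-2-one | OC/C(C)=C\[C@@H]1OC(=O)C[C@H]1[C@H](O[Si](C)(C)C(C)(C)C)/C=C(/C)C=C | intermediate
24 | (2Z)-3-{(2S,3R)-3-[(1R,2Z)-1-TBSO-3-methylpenta-2,4-dien-1-yl]-5-oxooxolan-2-yl}-2-methylprop-2-enal | O=C/C(C)=C\[C@@H]1OC(=O)C[C@H]1[C@H](O[Si](C)(C)C(C)(C)C)/C=C(/C)C=C | intermediate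
25 | (1E,2Z)-oxime of 24 (seco aldoxime) | O/N=C/C(C)=C\[C@@H]1OC(=O)C[C@H]1[C@H](O[Si](C)(C)C(C)(C)C)/C=C(/C)C=C | intermediate
26 | hydroximoyl chloride of 25 (not isolated) | O/N=C(\Cl)/C(C)=C\[C@@H]1OC(=O)C[C@H]1[C@H](O[Si](C)(C)C(C)(C)C)/C=C(/C)C=C | intermediate
27 | conjugated nitrile oxide (not isolated) | [O-][N+]#C/C(C)=C\[C@@H]1OC(=O)C[C@H]1[C@H](O[Si](C)(C)C(C)(C)C)/C=C(/C)C=C | intermediate
28 | (1S,6S,7R,8R,4Z,9Z)-8-TBSO-3,1-(nitrilooxy)germacra-4,9-dien-12,6-olide | C1C(=O)O[C@H]2/C=C(/C)C3=NO[C@@H](C3)/C(C)=C\[C@@H](O[Si](C)(C)C(C)(C)C)[C@H]12 | intermediate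
29 | lithium enolate of 28 (not isolated) | C1=C(O[Li])O[C@H]2/C=C(/C)C3=NO[C@@H](C3)/C(C)=C\[C@@H](O[Si](C)(C)C(C)(C)C)[C@H]12 | intermediate
30 | (1S,6S,7R,8R,11S,4Z,9Z)-13-(dimethylamino)-8-TBSO-3,1-(nitrilooxy)germacra-4,9-dien-12,6-olide | CN(C)C[C@H]1C(=O)O[C@H]2/C=C(/C)C3=NO[C@@H](C3)/C(C)=C\[C@@H](O[Si](C)(C)C(C)(C)C)[C@H]12 | intermediate
31 | (1S,6S,7S,8R,11S,4Z,9Z)-13-(dimethylamino)-8-hydroxy-3,1-(nitrilooxy)germacra-4,9-dien-12,6-olide | CN(C)C[C@H]1C(=O)O[C@H]2/C=C(/C)C3=NO[C@@H](C3)/C(C)=C\[C@@H](O)[C@H]12 | intermediate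
32 | (2Z)-2-methylbut-2-enoic acid (angelic acid) | C/C=C(/C)C(=O)O | starting material
33 | angelic 2,4,6-trichlorobenzoic anhydride (not isolated) | C/C=C(/C)C(=O)OC(=O)c1c(Cl)cc(Cl)cc1Cl | intermediate
34 | (1S,6S,7R,8R,11S,4Z,9Z)-8-angeloyloxy-13-(dimethylamino)-3,1-(nitrilooxy)germacra-4,9-dien-12,6-olide | CN(C)C[C@H]1C(=O)O[C@H]2/C=C(/C)C3=NO[C@@H](C3)/C(C)=C\[C@@H](OC(=O)/C(C)=C\C)[C@H]12 | intermediate
35 | (1S,6S,7R,8R,11S,4Z,9Z)-8-angeloyloxy-13-(dimethylamino)-1-hydroxy-3-iminogermacra-4,9-dien-12,6-olide (not isolated) | CN(C)C[C@H]1C(=O)O[C@H]2/C=C(/C)C(=N)C[C@H](O)/C(C)=C\[C@@H](OC(=O)/C(C)=C\C)[C@H]12 | intermediate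
36 | (1S,6S,7R,8R,11S,4Z,9Z)-8-angeloyloxy-13-(dimethylamino)-1-hydroxy-3-oxogermacra-4,9-dien-12,6-olide | CN(C)C[C@H]1C(=O)O[C@H]2/C=C(/C)C(=O)C[C@H](O)/C(C)=C\[C@@H](OC(=O)/C(C)=C\C)[C@H]12 | intermediate
37 | (1S,3S,6S,7R,8R,11S,4Z,9Z)-8-angeloyloxy-13-(dimethylamino)-1,3-dihydroxygermacra-4,9-dien-12,6-olide | CN(C)C[C@H]1C(=O)O[C@H]2/C=C(/C)[C@@H](O)C[C@H](O)/C(C)=C\[C@@H](OC(=O)/C(C)=C\C)[C@H]12 | intermediate
38 | 13-trimethylammonium iodide of 37 (not isolated) | C[N+](C)(C)C[C@H]1C(=O)O[C@H]2/C=C(/C)[C@@H](O)C[C@H](O)/C(C)=C\[C@@H](OC(=O)/C(C)=C\C)[C@H]12.[I-] | intermediate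
39 | (1S,3S,6S,7R,8R,4Z,9Z)-8-angeloyloxy-1,3-dihydroxygermacra-4,9,11(13)-trien-12,6-olide (CNP0152559.1) | C=C1C(=O)O[C@H]2/C=C(/C)[C@@H](O)C[C@H](O)/C(C)=C\[C@@H](OC(=O)/C(C)=C\C)[C@H]12 | target

## Step count and least certain steps

Total: 22 steps. Longest linear sequence: 19 steps (steps 1–3, 5–9 and 12–22, from 1 to 39).

Step 16 (key step). The bridged ten-membered closure is slow, so three things may go wrong:
- dimerisation or oligomerisation of the conjugated nitrile oxide;
- cycloaddition at the internal C9=C10 alkene through a seven-membered fused transition state;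
- addition to the wrong diene face.

The fallback separates dipole chemistry from ring closure. It sets out from 18 and 14. Compound 18 would be oxidised with MnO2 to (Z)-3-iodo-2-methylprop-2-enal F1 and condensed with hydroxylamine to its oxime F2. The nitrile oxide from F2 (NaOCl, CH2Cl2) would be added intermolecularly to the diene terminus of 14 to give the 5-dienyl-3-(iodoalkenyl)dihydroisoxazole F3; the two C1 epimers would have to be separated, as nothing controls that centre. Periodinane oxidation would give aldehyde F4. An intramolecular Nozaki–Hiyama–Kishi reaction (CrCl2, NiCl2 cat., DMSO/THF, high dilution) would close C5–C6 to the ten-membered hydroxy ester F5. Lactonisation with catalytic KOtBu in THF returns to the route at 28.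

Step 12. Three processes threaten it:
- poor Felkin–Anh face selectivity at C6, because the β-silyloxy group and the α-branch work in opposite senses;
- enolisation of the α-branched aldehyde by the basic vinyllithium;
- incomplete or misdirected closure of the lithium alkoxide, since silyl migration from O8 to O6 would let O8 lactonise.

The fallback replaces the basic, substrate-controlled addition by a ligand-controlled Nozaki–Hiyama–Kishi coupling. It sets out from 19 and 15 and uses CrCl2, catalytic NiCl2 and a chiral oxazoline–sulfonamide ligand in THF. This should give the (6S)-hydroxy ester F6 under non-basic conditions; F6 is closed with catalytic KOtBu in THF at 0 °C and rejoins the route at 22.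

Step 20. Once the N–O bond is cut, the β-hydroxy enone may dehydrate or open by retro-aldol. At 75 °C the substrate may also lose dimethylamine thermally, or its angelate may isomerise. The fallback moves the cleavage to the simpler compound 28 and accepts a diol protecting group:
- 28 with Mo(CO)6 gives β-hydroxy enone F7, which is reduced at once with Me4NBH(OAc)3 to diol F8.
- 2,2-Dimethoxypropane with pyridinium tosylate gives acetonide F9.
- LiN(SiMe3)2 and dimethylmethyleneammonium iodide give Mannich base F10.
- HF·pyridine gives alcohol F11.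
- Mixed-anhydride angeloylation gives F12.
- Aqueous acetic acid removes the acetonide and rejoins the route at 37.

Step 21. Undirected hydride attack may compete with delivery from O1 if the ring holds the C3 carbonyl away from O1, which would give the cis-diol; conjugate reduction of the enone is a lesser risk. The fallback changes from internal to external control: 36 would be reduced with (R)-2-methyl-CBS-oxazaborolidine and catecholborane in toluene at −78 °C, with the alkenyl side as the large group, to reach 37 directly. No new compound is made.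

Step 19. The angeloyl unit may isomerise to the tigloyl unit through reversible conjugate addition, or acylation of the hindered C8 hydroxyl may be too slow. The fallback builds the Z-enoate on the substrate. Compound 31 would be esterified (carbodiimide) with 2-[bis(2,2,2-trifluoroethoxy)phosphoryl]propanoic acid to phosphonate ester F13. A Z-selective Horner–Wadsworth–Emmons reaction of the Still–Gennari type (KN(SiMe3)2, 18-crown-6, acetaldehyde, THF, −78 °C) then gives 34.

## Further compounds

F1 | step 16 | (2Z)-3-iodo-2-methylprop-2-enal | O=C/C(C)=C\I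
F2 | step 16 | (1E,2Z)-3-iodo-2-methylprop-2-enal oxime | O/N=C/C(C)=C\I
F3 | step 16 | tert-butyl (3R,4R,5Z)-4-TBSO-3-(hydroxymethyl)-6-{(5S)-3-[(1Z)-1-iodoprop-1-en-2-yl]-4,5-dihydro-1,2-oxazol-5-yl}hept-5-enoate | OC[C@@H](CC(=O)OC(C)(C)C)[C@H](O[Si](C)(C)C(C)(C)C)/C=C(/C)[C@@H]1CC(/C(C)=C\I)=NO1
F4 | step 16 | tert-butyl (3S,4R,5Z)-4-TBSO-3-formyl-6-{(5S)-3-[(1Z)-1-iodoprop-1-en-2-yl]-4,5-dihydro-1,2-oxazol-5-yl}hept-5-enoate | O=C[C@@H](CC(=O)OC(C)(C)C)[C@H](O[Si](C)(C)C(C)(C)C)/C=C(/C)[C@@H]1CC(/C(C)=C\I)=NO1
F5 | step 16 | tert-butyl ester of (1S,6S,7R,8R,4Z,9Z)-6-hydroxy-8-TBSO-3,1-(nitrilooxy)germacra-4,9-dien-12-oic acid | CC(C)(C)OC(=O)C[C@@H]1[C@@H](O)/C=C(/C)C2=NO[C@@H](C2)/C(C)=C\[C@H]1O[Si](C)(C)C(C)(C)C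
F6 | step 12 | tert-butyl (3R,4R,5Z)-4-TBSO-3-[(1S,2Z)-4-TBSO-1-hydroxy-3-methylbut-2-en-1-yl]-6-methylocta-5,7-dienoate | CC(C)(C)[Si](C)(C)OC/C(C)=C\[C@H](O)[C@@H](CC(=O)OC(C)(C)C)[C@H](O[Si](C)(C)C(C)(C)C)/C=C(/C)C=C
F7 | step 20 | (1S,6S,7R,8R,4Z,9Z)-1-hydroxy-3-oxo-8-TBSO-germacra-4,9-dien-12,6-olide | C1C(=O)O[C@H]2/C=C(/C)C(=O)C[C@H](O)/C(C)=C\[C@@H](O[Si](C)(C)C(C)(C)C)[C@H]12
F8 | step 20 | (1S,3S,6S,7R,8R,4Z,9Z)-1,3-dihydroxy-8-TBSO-germacra-4,9-dien-12,6-olide | C1C(=O)O[C@H]2/C=C(/C)[C@@H](O)C[C@H](O)/C(C)=C\[C@@H](O[Si](C)(C)C(C)(C)C)[C@H]12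
F9 | step 20 | 1,3-O-isopropylidene acetal of F8 | C1C(=O)O[C@H]2/C=C(/C)[C@@H]3C[C@H](OC(C)(C)O3)/C(C)=C\[C@@H](O[Si](C)(C)C(C)(C)C)[C@H]12
F10 | step 20 | (11S)-13-(dimethylamino) derivative of F9 | CN(C)C[C@H]1C(=O)O[C@H]2/C=C(/C)[C@@H]3C[C@H](OC(C)(C)O3)/C(C)=C\[C@@H](O[Si](C)(C)C(C)(C)C)[C@H]12
F11 | step 20 | 8-hydroxy compound from F10 | CN(C)C[C@H]1C(=O)O[C@H]2/C=C(/C)[C@@H]3C[C@H](OC(C)(C)O3)/C(C)=C\[C@@H](O)[C@H]12
F12 | step 20 | 8-angelate of F11 (1,3-acetonide of 37) | CN(C)C[C@H]1C(=O)O[C@H]2/C=C(/C)[C@@H]3C[C@H](OC(C)(C)O3)/C(C)=C\[C@@H](OC(=O)/C(C)=C\C)[C@H]12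
F0 | step 21 | none | none
F13 | step 19 | 8-O-{2-[bis(2,2,2-trifluoroethoxy)phosphoryl]propanoyl} ester of 31 (mixture at the phosphonate α-carbon) | CN(C)C[C@H]1C(=O)O[C@H]2/C=C(/C)C3=NO[C@@H](C3)/C(C)=C\[C@@H](OC(=O)C(C)P(=O)(OCC(F)(F)F)OCC(F)(F)F)[C@H]12
A1 | alternative 1 | (3S)-5-[(4-methoxyphenyl)methoxy]pent-1-yn-3-ol | COc1ccc(COCC[C@H](O)C#C)cc1
A2 | alternative 1 | tert-butyl (3S,4S,5Z)-4-TBSO-3-formyl-6-iodohept-5-enoate | O=C[C@@H](CC(=O)OC(C)(C)C)[C@H](O[Si](C)(C)C(C)(C)C)/C=C(/C)I
A3 | alternative 1 | C1–C10 seco chain (1-OPMB, 3- and 6-hydroxyls, 8-OTBS, C10 vinyl iodide, C12 tert-butyl ester) | COc1ccc(COCC[C@H](O)/C(C)=C\[C@H](O)[C@@H](CC(=O)OC(C)(C)C)[C@H](O[Si](C)(C)C(C)(C)C)/C=C(/C)I)cc1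
A4 | alternative 2 | seco C2 iodide with C1 as 2-alkenyl-1,3-dithiane | IC[C@H](O[Si](CC)(CC)CC)/C(C)=C\[C@H](OCc1ccc(OC)cc1)[C@@H](C(=C)COCc1ccc(OC)cc1)[C@H](O[Si](C)(C)C(C)(C)C)/C=C(/C)C1SCCCS1
A5 | alternative 2 | ten-membered ring with C1 as spiro-1,3-dithiane | C1CSC2(SC1)C[C@H](O[Si](CC)(CC)CC)/C(C)=C\[C@H](OCc1ccc(OC)cc1)[C@@H](C(=C)COCc1ccc(OC)cc1)[C@H](O[Si](C)(C)C(C)(C)C)/C=C2/C
A6 | alternative 3 | ten-membered 6-hydroxy-7-ethynyl carbinol (1,3-bis-OTBS, 8-angelate) | C#C[C@@H]1[C@@H](O)/C=C(/C)[C@@H](O[Si](C)(C)C(C)(C)C)C[C@H](O[Si](C)(C)C(C)(C)C)/C(C)=C\[C@H]1OC(=O)/C(C)=C\C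
A7 | alternative 3 | 1,3-bis-TBS ether of 39 | C=C1C(=O)O[C@H]2/C=C(/C)[C@@H](O[Si](C)(C)C(C)(C)C)C[C@H](O[Si](C)(C)C(C)(C)C)/C(C)=C\[C@@H](OC(=O)/C(C)=C\C)[C@H]12
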